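By 30.0 min the dusk flask had lost 91.6% of its starting material, yet target read 46.5%. Even with one starting material held on every catalyst, a side share σ (lost starting material that is neither target nor on the catalyst) stood at 47.4%, as a reading.

| flask | starting material | reagent | free catalyst | remark |
|---|---|---|---|---|
| noon | 1.5 M | 0.95 equiv | 2.5 mol% | the very flask that is asked about, followed so far |
| dusk | 1.5 M | 0.95 equiv | 1.7 mol% | run made earlier |
| flask | 1.5 M | 0.950 equiv | 2.5 mol% |  |

| run | time / min | target / % | starting material / % |
|---|---|---|---|
| noon | 0.500 | 1.0 | 94.0 |
| noon | 1.00 | 3.5 | 87.9 |
| noon | 2.50 | 7.7 | 74.5 |
| noon | 6.00 | 19.6 | 49.9 |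
| dusk | 8.00 | 17.4 | 48.8 |
| dusk | 15.0 | 28.9 | 28.8 |
| dusk | 25.0 | 40.7 | 12.4 |
| dusk | 30.0 | 46.5 | 8.4 |

(each reading ± 1 percentage point)

* apparent order in free catalyst when 5.0% of the starting material are converted (percent change of the rate of making target for one percent more free catalyst charged)
* apparent order in reagent when 5.0% of the starting material are converted (percent change of the rate of making target for one percent more reagent charged)
* factor on the rate of making target when 5.0% of the starting material are converted if free catalyst is charged twice over

- no earlier run changes the charge of reagent; that part of a forecast is a guess

I turned the reagent first. With e its equivalents and one reagent per target, I defined the break-even side share σ* = 1 − e, the side share at which reagent and starting material would end together, here 5.00%. When starting material is used up and the catalyst holds none of it, the reagent left, as a share of its own charge, is (σ − σ*)/e. The dusk reading lay well above σ*, so I did not expect the reagent, the smaller charge, to act as limiting reagent. I took it as one link of a chain and put its order between zero and one, a guess since no run varied it.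

Then I turned the free catalyst. The conversion asked about is twice the catalyst charge, and at 0.500 min the noon flask read target 1.0% against a loading of 2.5 mol%. I read that as a cycle still filling, so I took the catalyst order below one and the doubling factor below 2.

The forecast gave a catalyst order of 1, a reagent order of 0.6 and a doubling factor of 1.95, holding that “The target-forming path is therefore also catalyst-driven”.

The noon flask gave a reagent order of 0.54, then a catalyst order of 0.62 and a doubling factor of 1.21.

    2 starting material → homo dimer (k = 4.60 × 10⁻⁴ L mol⁻¹ s⁻¹)
    catalyst intermediate B → free catalyst + target (k = 0.0640 s⁻¹)
    reagent + catalyst intermediate A → catalyst intermediate B (k = 0.0520 L mol⁻¹ s⁻¹)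
    starting material + free catalyst → catalyst intermediate A (k = 0.0730 L mol⁻¹ s⁻¹)

The step to homo dimer needs no catalyst, and it accounts for part of the low catalyst order: in the simulated run without that step, the order rose from 0.62 to 1.0. In the noon flask at 300 min, homo dimer, the side share there, held 37.7% of the starting material, against σ* of 5.00%. The balance then gave 34.5% of the reagent left, and the flask held 34.5%, with starting material at 0%.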